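A direct plan would make ring A first: diene A1 and bromoalkynone A2 would give bromoresorcinol ketone A3 by Diels–Alder benzannulation; benzylation, enolate acylation to diketone A4, copper-catalysed O-arylation to dibenzyl flavone A5 and hydrogenolysis would follow. Its weakest steps would be:
- the cycloaddition, in which a methoxy-bearing diene terminus would have to attack a labile bromoalkynone with one regiochemistry;
- the C–O ring closure at a bromide flanked by two ortho substituents, where C–Br reduction would compete;
- the benzylation and hydrogenolysis pair, which would add length without complexity.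

**New strategy.** Ring A is cut at C5–C6 and C7–C8 and is made last. Its C5 and C7 oxygens are 1,3-related, a latent 1,3-diketone, and C8 with its methoxy group hangs on C8a just as the hydroxymethyl carbon hangs on the ring of kojic acid, which already holds O1, C2, C3, C4, C4a, C8a and C8. After arylation at C2 and carboxylation at C4a, one operation acylates the methoxymethyl carbanion with a propanoyl donor and closes the new ketone onto the ester, giving ring A with the free 5,7-diol, the 6-methyl and the 8-methoxy group fixed by connectivity. No cycloaddition, phenol protection or aryl C–O coupling remains.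

Key step: step 7

Remark: flavone numbering is used for the target (O1, C2 to C4, C4a, C5 to C8, C8a; ring A benzenoid, ring B the 4-methoxyphenyl group, ring C the pyranone); the target has no stereocentre, and electrophiles are assumed to enter kojic acid at C6, ortho to its enolic hydroxyl, as in its Mannich and aldol reactions.

Step 1
Reactants: 1 kojic acid [5-hydroxy-2-(hydroxymethyl)-4H-pyran-4-one]
Product: 2 2-bromo-3-hydroxy-6-(hydroxymethyl)-4H-pyran-4-one
Conditions: NBS (1.05 equiv), DMF, 0 °C → rt, dark
Reagents that add atoms: N-bromosuccinimide, O=C1CCC(=O)N1Br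
Why: Electrophilic bromination should take place at C6 of kojic acid, the ring carbon ortho to the enolic hydroxyl, because the other ring C–H lacks this activation.

Step 2
Reactants: 2 2-bromo-3-hydroxy-6-(hydroxymethyl)-4H-pyran-4-one
Product: 3 2-bromo-3-methoxy-6-(methoxymethyl)-4H-pyran-4-one
Conditions: MeI (10 equiv), Ag2O (3 equiv), MeCN, 40 °C, dark
Reagents that add atoms: iodomethane, CI
Why: Purdie methylation should etherify the enolic and the primary hydroxyl group in one operation without free alkoxide, which would displace the bromide of this vinylogous acyl bromide.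

Step 3
Reactants: 3 2-bromo-3-methoxy-6-(methoxymethyl)-4H-pyran-4-one; 4 (4-methoxyphenyl)boronic acid
Product: 5 3-methoxy-6-(methoxymethyl)-2-(4-methoxyphenyl)-4H-pyran-4-one
Conditions: PdCl2(dppf) (3 mol %), K3PO4, 1,4-dioxane–H2O (10:1), 80 °C
Reagents that add atoms: none
Why: Suzuki–Miyaura coupling should be easy at the 2-bromo-4-pyranone carbon, a β-bromoenone that adds readily to zerovalent palladium, and it sets the bond between ring C and ring B.

Step 4
Reactants: 5 3-methoxy-6-(methoxymethyl)-2-(4-methoxyphenyl)-4H-pyran-4-one
Product: 6 3-iodo-5-methoxy-2-(methoxymethyl)-6-(4-methoxyphenyl)-4H-pyran-4-one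
Conditions: NIS (1.1 equiv), CF3CO2H (0.3 equiv), MeCN, rt, dark
Reagents that add atoms: N-iodosuccinimide, O=C1CCC(=O)N1I
Why: Electrophilic iodination should take the one remaining C–H of the pyranone, the β-carbon of the ring enol ether, in preference to the anisyl ring, which is deactivated by conjugation with the electron-poor C2 of the pyranone.

Step 5
Reactants: 6 3-iodo-5-methoxy-2-(methoxymethyl)-6-(4-methoxyphenyl)-4H-pyran-4-one
Product: 7 methyl 5-methoxy-2-(methoxymethyl)-6-(4-methoxyphenyl)-4-oxo-4H-pyran-3-carboxylate
Conditions: Pd(OAc)2 (5 mol %), Xantphos (6 mol %), CO (1 atm), Et3N (2 equiv), MeOH–DMF (1:2), 70 °C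
Reagents that add atoms: carbon monoxide, [C-]#[O+]; methanol, CO
Why: Palladium-catalysed methoxycarbonylation of the alkenyl iodide (oxidative addition to zerovalent palladium, CO insertion, methanolysis of the acylpalladium species) installs the future C5 at the carboxylic acid oxidation level.

Step 6
Reactants: 8 1H-benzotriazole; 9 propanoyl chloride
Product: 10 1-(1H-benzotriazol-1-yl)propan-1-one
Conditions: Et3N (1.1 equiv), CH2Cl2, 0 °C → rt
Reagents that add atoms: none
Why: N-Acylation of benzotriazole by the acid chloride gives a neutral acyl donor of the kind known to acylate ketone and β-keto ester enolates on carbon.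

Step 7
Reactants: 7 methyl 5-methoxy-2-(methoxymethyl)-6-(4-methoxyphenyl)-4-oxo-4H-pyran-3-carboxylate; 10 1-(1H-benzotriazol-1-yl)propan-1-one
Product: 12 5,7-dihydroxy-3,8-dimethoxy-2-(4-methoxyphenyl)-6-methyl-4H-chromen-4-one, via side-chain ketone 11 (not isolated)
Conditions: NaH (4.5 equiv), THF, 0 °C → rt; then 10 (1.15 equiv), 0 °C → rt; then t-BuOH (0.3 equiv), 55 °C; 1 M HCl
Reagents that add atoms: none
Why: Proposed new method: NaH removes a proton from the methoxymethyl carbon of 7, which is vinylogously activated by the ring ketone and the 3-ester, the dienolate is acylated at that carbon by the neutral donor 10 (O- or C3-acylated material is itself an active acyl donor and is returned by benzotriazolide), and the more acidic ketone 11 is held as its enolate; sodium tert-butoxide formed in the flask then gives access to the α′-enolate at the ethyl CH2, which attacks the neighbouring ester, methoxide leaves, and the cyclic 1,3-diketone tautomerises through its C6 and C8 hydrogens to the resorcinol. The closest known reaction type is the toluate-anion annulation, in which the lateral carbanion of an ortho-methylbenzoate is acylated and the resulting 2-(2-oxoalkyl)benzoate is closed by Dieckmann-type condensation to a naphthalene-1,3-diol; lateral deprotonation of 2-alkyl-4-pyranones and C-acylation of stabilised enolates by N-acylbenzotriazoles are likewise known, but their union on a 4-pyranone-3-carboxylate is not. Ring A closes as a [4+2] condensation, C8–C8a–C4a–C5 of the pyranone joining C7–C6 of the propanoyl unit through a Claisen acylation (C7–C8) followed by a 6-exo-trig intramolecular Claisen closure (C5–C6). No stereocentre is set: C8 of 11 is racemic and becomes trigonal on aromatisation. The step needs closure through carbon and not through the enolate oxygen, which would give an enol lactone; the methoxide set free should reopen such a lactone to 11, whereas aromatisation to the bis-phenoxide is irreversible, so the material should drain to 12. The positions of the 5- and 7-hydroxyl groups, the 6-methyl and the 8-methoxy group need no control, because each follows from the connectivity of 7 and of the propanoyl unit.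

**Compound list**
1 | kojic acid, 5-hydroxy-2-(hydroxymethyl)-4H-pyran-4-one | OCc1cc(=O)c(O)co1 | starting material
2 | 2-bromo-3-hydroxy-6-(hydroxymethyl)-4H-pyran-4-one | OCc1cc(=O)c(O)c(Br)o1 | intermediate
3 | 2-bromo-3-methoxy-6-(methoxymethyl)-4H-pyran-4-one | COCc1cc(=O)c(OC)c(Br)o1 | intermediate
4 | (4-methoxyphenyl)boronic acid | COc1ccc(B(O)O)cc1 | starting material
5 | 3-methoxy-6-(methoxymethyl)-2-(4-methoxyphenyl)-4H-pyran-4-one | COCc1cc(=O)c(OC)c(-c2ccc(OC)cc2)o1 | intermediate
6 | 3-iodo-5-methoxy-2-(methoxymethyl)-6-(4-methoxyphenyl)-4H-pyran-4-one | COCc1oc(-c2ccc(OC)cc2)c(OC)c(=O)c1I | intermediate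
7 | methyl 5-methoxy-2-(methoxymethyl)-6-(4-methoxyphenyl)-4-oxo-4H-pyran-3-carboxylate | COCc1oc(-c2ccc(OC)cc2)c(OC)c(=O)c1C(=O)OC | intermediate
8 | 1H-benzotriazole | c1ccc2[nH]nnc2c1 | starting material
9 | propanoyl chloride | CCC(=O)Cl | starting material
10 | 1-(1H-benzotriazol-1-yl)propan-1-one | CCC(=O)n1nnc2ccccc21 | intermediate
11 | methyl 5-methoxy-2-(1-methoxy-2-oxobutyl)-6-(4-methoxyphenyl)-4-oxo-4H-pyran-3-carboxylate (racemic, not isolated) | CCC(=O)C(OC)c1oc(-c2ccc(OC)cc2)c(OC)c(=O)c1C(=O)OC | intermediate
12 | 5,7-dihydroxy-3,8-dimethoxy-2-(4-methoxyphenyl)-6-methyl-4H-chromen-4-one | COc1ccc(-c2oc3c(OC)c(O)c(C)c(O)c3c(=O)c2OC)cc1 | target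

Total step count: 7. Longest linear sequence: 6 steps (steps 1 to 5 and step 7); step 6 prepares the acyl donor.

**Steps most likely to fail**

1. Step 7 (the proposed new method). The ester-stabilised dienolate may be too weak a carbon nucleophile or may be acylated on oxygen, and the side-chain enolate may close through oxygen instead of carbon. The fallback makes the same bonds by known reactions in another order and sets out from iodide 6, where the lateral anion is not stabilised by an ester. Deprotonation with LiN(SiMe3)2 (THF, −78 °C) and acylation with N-methoxy-N-methylpropanamide would give 3-iodo-5-methoxy-2-(1-methoxy-2-oxobutyl)-6-(4-methoxyphenyl)-4H-pyran-4-one F1. Methoxycarbonylation under the conditions of step 5 would give ketone 11, now isolated, where the fallback comes back to the route. NaOMe in MeOH would then close 11 to 12 as a separate intramolecular Claisen condensation.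

2. Step 4. Iodination of the anisyl ring or oxidation at the methoxymethyl carbon may compete with substitution at the pyranone C–H. The fallback halogenates before ring B is present and sets out from bromide 3. NBS should give 2,5-dibromo-3-methoxy-6-(methoxymethyl)-4H-pyran-4-one F2. Suzuki–Miyaura coupling with 4 should then take place first at C2, the β-carbon of the enone and the more electron-poor C–Br bond, to give 3-bromo-5-methoxy-2-(methoxymethyl)-6-(4-methoxyphenyl)-4H-pyran-4-one F3. Methoxycarbonylation of F3 under the conditions of step 5 comes back to the route at 7.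

3. Step 5. Reductive loss of iodine, or conjugate attack of methanol or the amine on the pyranone, may outrun CO insertion at this alkenyl iodide, which is flanked on both sides. The fallback replaces the catalytic carbonylation by a polar carboxylation and sets out from 6. Iodine–magnesium exchange with i-PrMgCl·LiCl (THF, −40 °C) would give [5-methoxy-2-(methoxymethyl)-6-(4-methoxyphenyl)-4-oxo-4H-pyran-3-yl]magnesium chloride F4, and methyl chloroformate would convert it into 7, where it comes back to the route.

**Further compounds**
F1 | step 7 | 3-iodo-5-methoxy-2-(1-methoxy-2-oxobutyl)-6-(4-methoxyphenyl)-4H-pyran-4-one (racemic) | CCC(=O)C(OC)c1oc(-c2ccc(OC)cc2)c(OC)c(=O)c1I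
F2 | step 4 | 2,5-dibromo-3-methoxy-6-(methoxymethyl)-4H-pyran-4-one | COCc1oc(Br)c(OC)c(=O)c1Br
F3 | step 4 | 3-bromo-5-methoxy-2-(methoxymethyl)-6-(4-methoxyphenyl)-4H-pyran-4-one | COCc1oc(-c2ccc(OC)cc2)c(OC)c(=O)c1Br
F4 | step 5 | [5-methoxy-2-(methoxymethyl)-6-(4-methoxyphenyl)-4-oxo-4H-pyran-3-yl]magnesium chloride | COCc1oc(-c2ccc(OC)cc2)c(OC)c(=O)c1[Mg]Cl
A1 | direct plan | (1Z,3Z)-1,4-dimethoxy-2-methyl-1,3-bis(trimethylsilyloxy)buta-1,3-diene | CO/C=C(\O[Si](C)(C)C)/C(C)=C(/OC)O[Si](C)(C)C
A2 | direct plan | 4-bromo-1-methoxybut-3-yn-2-one | COCC(=O)C#CBr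
A3 | direct plan | 1-(2-bromo-4,6-dihydroxy-3-methoxy-5-methylphenyl)-2-methoxyethan-1-one | COCC(=O)c1c(O)c(C)c(O)c(OC)c1Br
A4 | direct plan | 1-[4,6-bis(benzyloxy)-2-bromo-3-methoxy-5-methylphenyl]-2-methoxy-3-(4-methoxyphenyl)propane-1,3-dione (racemic) | COc1ccc(C(=O)C(OC)C(=O)c2c(OCc3ccccc3)c(C)c(OCc3ccccc3)c(OC)c2Br)cc1
A5 | direct plan | 5,7-bis(benzyloxy)-3,8-dimethoxy-2-(4-methoxyphenyl)-6-methyl-4H-chromen-4-one | COc1ccc(-c2oc3c(OC)c(OCc4ccccc4)c(C)c(OCc4ccccc4)c3c(=O)c2OC)cc1
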